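We start from the amounts: each electrophile in the flask gets 1.50 equiv of nucleophile and 1.20 equiv of free base, so on paper neither should run short.

| flask | electrophile | nucleophile | free base | temperature | remark | time |
|---|---|---|---|---|---|---|
| red | 0.050 M | 1.5 equiv | 1.2 equiv | 60 °C | the very flask that is asked about, followed so far |  |
| blue | 0.050 M | 1.5 equiv | 1.2 equiv | 66 °C | run made earlier |  |
| flask | 0.050 M | 1.50 equiv | 1.20 equiv | 60 °C |  | 1.0 h |

| run | time / min | target / % |
|---|---|---|
| red | 6.00 | 10 |
| red | 15.0 | 15 |
| red | 30.0 | 24 |
| red | 50.0 | 27 |
| blue | 6.00 | 16 |
| blue | 15.0 | 23 |
| blue | 30.0 | 28 |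
| blue | 50.0 | 32 |

(readings scatter by 1.5 percentage points)

- gamma: at 1.0 h add free base, 100 % of the amount charged, then wait 2.0 h
- eta: at 1.0 h raise the temperature by 15 K, then wait 2.0 h
- delta: change nothing and wait 2.0 h more
- zeta: at 1.0 h add electrophile, 50.0 % of the amount charged, then wait 2.0 h
- beta: at 1.0 h add free base, 100 % of the amount charged, then wait 2.0 h

- target, in percent of the electrophile first charged, at 1.0 h
- which option adds most target ("none" when 2 percentage points or less is all one gets) (gamma / eta / delta / zeta / beta / none)
- target present, in percent of the electrophile first charged, after eta
- target present, in percent of the electrophile first charged, after delta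

- in percentages every species weighs as the electrophile in it: one side product counts as two
- for target the crystals are counted in
- as a solid, counted per litre of solution: crystals
- the volume of additions can be left aside
- steps thought possible: electrophile + nucleophile -> acid set free + target; nucleophile + acid set free <-> protonated nucleophile; acid set free + free base <-> salt of the base; electrophile + target -> side product; nucleophile <-> dormant form; crystals <-> target

But the red run, which is this flask followed so far, reaches 10 % at 6.00 min and then adds 3 percentage points between 30.0 min and 50.0 min. The blue run at 66 °C starts faster than the red run, 16 % against 10 %, yet its last reading is 32 %, so the blue run slows down too.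

Our own reckoning takes the acid as caught at once and asks what nucleophile stays free. If the nucleophile drains away by fixed shares of its charge, it acts as limiting reagent despite that charge, and at a given electrophile charge, free base charge, temperature and time, target should follow the nucleophile charged. So we carry one quantity: the last red reading, taken at 50.0 min, divided by the equivalents of nucleophile charged, 18.0 %, the nucleophile yield. It rests on one reading, with the scatter of 1.5 points in that reading.

The forecast gives 28.5 % now, names eta as best with 38 % after it, and gives 32 % after waiting. On the stall it says: “The stall looks more like loss of active nucleophile to the dormant form”.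

    electrophile + nucleophile → acid set free + target (k = 0.316 M⁻¹ min⁻¹, Ea = 72.0 kJ mol⁻¹)
    nucleophile + acid set free ⇌ protonated nucleophile, settled at all times (K = 45000 M⁻¹, ΔH = −14.0 kJ mol⁻¹)
    acid set free + free base ⇌ salt of the base, settled at all times (K = 1100 M⁻¹, ΔH = −3.00 kJ mol⁻¹)
    electrophile + target → side product (k = 0.276 M⁻¹ min⁻¹, Ea = 52.0 kJ mol⁻¹)
    nucleophile ⇌ dormant form (K = 2.00, k = 0.0378 min⁻¹, Ea = 102 kJ mol⁻¹, ΔH = −12.0 kJ mol⁻¹)
    crystals ⇌ target, rate k6*(cs6 - [target]) while solid is left; crystals form when [target] > cs6 (solubility = 7.80 mM, k = 7.76 min⁻¹)
    (constants at 60 °C)

The flask gives 28.6 % at 1.0 h, and eta is best, adding 13 points and ending at 41.6 %, while waiting ends at 32.9 %. At 60.0 min the flask has 15.7 % of its charged nucleophile free, against 55.1 % of its charged electrophile. Its nucleophile yield at 1.0 h is 19.1 %, beside the 18.0 % read from the red run at 50.0 min.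

For the flask with 0.600 equiv of nucleophile, other charges and the time unchanged, the nucleophile yield read at 50.0 min gives 10.8 % of target. The computed flask gives 10.6 % at 60.0 min.

The data come from a simulation for substances that don't exist, noise included.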